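**Retrosynthesis**
1. The target (9) comes from hydroxyl-directed exo epoxidation of the bicyclic allylic alcohol 8.
2. Compound 8, a 1-hydroxybicyclo[3.3.1]non-2-en-9-one, comes from a second α,α′-annulation of the cyclohexanone 6 with propynal (7). Michael addition at the hydroxylated carbon forms the bridgehead tertiary carbinol and the C2=C3 alkene, and a bridging aldol sets the C4-OH.
3. Compound 6 comes from an organocatalytic asymmetric Michael/aldol annulation of hydroxyacetone (5) with an in-situ α-(decenoylamino)acrolein. This forms the first ring and sets the C7-N and C6-OH stereocentres.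
4. The acrolein acetal 4 is made from decenoic acid (1) by amide formation and Cu-catalysed N-vinylation. Ring order: monocycle (ring B), then the bridging ring (ring A), then the epoxide.

Assumption: propynal (7) is used as a freshly prepared cold solution (MnO2 oxidation of propargyl alcohol), and 2-bromo-3,3-diethoxypropene (3) is commercial. The catalyst pseudoenantiomer in each annulation is chosen to give the configuration drawn.

**Step 1**
Reactants: 1 (E)-dec-2-enoic acid
Product: 2 (E)-dec-2-enamide
Conditions: CDI, THF, rt, 1 h; then aq. NH3, 0 °C to rt
Reagents that add atoms: ammonia, N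
Why: Acid activation as the acyl imidazolide followed by ammonolysis gives the primary amide, and the E-enoate is untouched.

**Step 2**
Reactants: 2 (E)-dec-2-enamide; 3 2-bromo-3,3-diethoxyprop-1-ene
Product: 4 (E)-N-(3,3-diethoxyprop-1-en-2-yl)dec-2-enamide
Conditions: CuI (10 mol%), N,N′-dimethylethylenediamine (20 mol%), K3PO4, dioxane, 100 °C
Reagents that add atoms: none
Why: Cu-catalysed Goldberg-type N-vinylation of the primary amide gives the enamide. The acetal masks the sensitive α-amidoacrolein, which is released slowly in Step 3.

**Step 3**
Reactants: 4 (masked acceptor); 5 hydroxyacetone (3 equiv)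
Product: 6 (E)-N-(2,5-dihydroxy-4-oxocyclohexyl)dec-2-enamide, all-cis (N, 2-OH and 5-OH on one face; SMILES below)
Conditions: 9-amino-9-deoxy-epi-quinine or 9-amino-9-deoxy-epi-quinidine (20 mol%, the pseudoenantiomer that delivers 6 as drawn), TFA (40 mol%), MeCN/H2O 9:1, 25 °C, 48 h, with 4 added by syringe pump
Reagents that add atoms: water, O (becomes the C2-OH oxygen after acetal hydrolysis)
Why: Organocatalytic asymmetric Michael/intramolecular aldol (α,α′-annulation).
- Acetal hydrolysis releases 2-(decenoylamino)acrolein (not isolated). The primary amine activates it as an iminium ion, and hydroxyacetone adds through its hydroxylated carbon, which is the electron-rich α-oxy-enamine/enol site. This sets the first stereocentre.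
- The same catalyst then forms the methyl-ketone enamine and closes the six-membered ring in a chair aldol.
- The aldehyde oxygen is held by the ammonium over the enamine nitrogen, which puts the new OH axial and the α-amido group equatorial, so they are cis. The carbinol carbon is epimerisable.

**Step 4**
Reactants: 6 (cyclohexanone); 7 propynal (1.5 equiv)
Product: 8 (E)-N-[(1,4,6-trihydroxy-9-oxobicyclo[3.3.1]non-2-en-7-yl)]dec-2-enamide
Conditions: 9-amino-9-deoxy-epi-quinine or 9-amino-9-deoxy-epi-quinidine (20 mol%, the pseudoenantiomer chosen for the required face), TFA (40 mol%), MeCN, 0 °C to rt, 24 h, with 7 added by syringe pump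
Reagents that add atoms: none
Why: Proposed new method: a second α,α′-annulation that builds a bicyclo[3.3.1]nonan-9-one with a bridgehead tertiary carbinol.
- The amine forms the α-oxygenated enamine at the CH(OH) carbon, which is more nucleophilic than the CH2 side. It adds to the β-carbon of the ynal on the face anti to the axial 2-OH.
- The resulting Z-enal (Z/E interconverts through iminium ions) is trapped by the enamine at the other α-carbon in a chair aldol, with the aldehyde O again H-bonded over N. This gives the exo, axial allylic C4-OH and locks the bridge.
- The closest known chemistry is the Stork and organocatalytic Michael-aldol α,α′-annulation of cyclohexanones with enals, and proline-type reaction of hydroxyacetone at its hydroxylated carbon.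
- The bridgehead cannot enolise, so the aldol adducts cannot epimerise afterwards.

**Step 5**
Reactants: 8 (bicyclic allylic alcohol)
Product: 9 target
Conditions: VO(acac)2 (5 mol%), TBHP (1.5 equiv), CH2Cl2, 0 °C
Reagents that add atoms: tert-butyl hydroperoxide, CC(C)(C)OO (supplies the epoxide O)
Why: Vanadium-catalysed hydroxyl-directed epoxidation. The exo, axial C4-OH delivers oxygen to the same exo face, which is also the less hindered face, giving the syn epoxy alcohol. The electron-poor enamide alkene, the ketone and the other hydroxyls are untouched.

**Compound list**
1 | (E)-dec-2-enoic acid | CCCCCCC/C=C/C(=O)O | starting material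
2 | (E)-dec-2-enamide | CCCCCCC/C=C/C(=O)N | intermediate
3 | 2-bromo-3,3-diethoxyprop-1-ene | C=C(Br)C(OCC)OCC | starting material
4 | (E)-N-(3,3-diethoxyprop-1-en-2-yl)dec-2-enamide | CCCCCCC/C=C/C(=O)NC(=C)C(OCC)OCC | intermediate
5 | hydroxyacetone | CC(=O)CO | starting material
6 | (E)-N-(2,5-dihydroxy-4-oxocyclohexyl)dec-2-enamide, all-cis | CCCCCCC/C=C/C(=O)N[C@H]1C[C@@H](O)C(=O)C[C@H]1O | intermediate
7 | propynal | C#CC=O | starting material
8 | (E)-N-(1,4,6-trihydroxy-9-oxobicyclo[3.3.1]non-2-en-7-yl)dec-2-enamide | CCCCCCC/C=C/C(=O)N[C@H]1C[C@@]2(O)C(=O)[C@H]([C@H](O)C=C2)[C@H]1O | intermediate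
9 | target | CCCCCCC/C=C/C(=O)N[C@H]1C[C@@]2(O)C(=O)[C@H]([C@H](O)[C@@H]3O[C@@H]32)[C@H]1O | target

**Total steps:** 5. **Longest linear sequence:** 5 (Steps 1→2→3→4→5).

**Three steps most likely to fail**
1. **Step 4 (the new annulation).** Michael addition may occur at the wrong α-carbon or at oxygen, and propynal may polymerise or consume the amine.
   - Fallback (known chemistry, stepwise route):
     - Protect the C2-OH of 6 as its TBS ether and oxidise to the 1,2-dione (Dess–Martin).
     - Add vinylMgBr at the less hindered carbonyl.
     - Perform an LDA/acrolein aldol at the only enolisable carbon.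
     - Close ring A by Grubbs II RCM, then remove the TBS group (TBAF) to give 8.
2. **Step 3.** The α-amidoacrolein may be too unreactive, may give the trans N/OH diastereomer, or may give low ee.
   - Fallback: run the known enamine Michael/aldol with acrolein instead, then carry on through Step 4.
   - Install nitrogen late through the C6-carbamate by Rh2(esp)2 intramolecular C–H amination (cis-oxazolidinone), hydrolysis, and N-acylation with the decenoyl group (from 1).
3. **Step 5.** The epoxidation may suffer from competing directing hydroxyls or low selectivity.
   - Fallback: MnO2 oxidation of the allylic C4-OH to the enone, nucleophilic epoxidation (TBHP/DBU), then directed ketone reduction (Me4NBH(OAc)3 or Luche) to restore the exo alcohol.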